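A direct plan would carry a protected 4-bromo-3-hydroxybenzaldehyde to the 2-arylacrylate A1, reduce and unmask it to the allylic alcohol A2, acylate the phenol alone (A3), epoxidise with Ti(OiPr)4, a tartrate ester and t-BuOOH to the epoxy alcohol A4, and acylate again.
Its weakest step would be the face-selective epoxidation of A3: 2-aryl allylic alcohols are the substrates this catalyst differentiates least well, the benzylic epoxy alcohol would sit next to titanium alkoxide, and the aryl ester could transesterify.
The phenol-only acylation of A2 would have to beat the primary alcohol and would install two identical esters in two steps.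
The assembly of the side chain of A1 would cost three steps for three carbons and pass through a polymerisable acrylate.

The route exploits a hidden symmetry: oxirane C2 carries two CH2–O arms (ring C3 and the exocyclic CH2O-acyl carbon), so it is the central carbon of a 2-arylglycerol and turns achiral when both arms are tied into an oxetane. The disconnection therefore runs from the oxirane to a bromohydrin and on to the achiral 3-aryl-3-silyloxyoxetane 10, whose skeleton comes from one aryllithium addition to oxetan-3-one. Enantioselective bromide opening of 10 sets the only stereocentre, decides which CH2 becomes ring C3, and installs the leaving group for 3-exo-tet closure. No alkene is epoxidised, the three side-chain carbons arrive together, and both esters go on in one operation.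

Key step: step 4

Assumption: the sense of induction of the squaramide catalyst on 10 cannot be predicted with certainty. The catalyst antipode that opens the pro-S CH2 (giving the S bromide) is used; if the first antipode tried gives the R bromide, its mirror image is taken.

Step 1
Reactants: 1 4-bromo-3-hydroxybenzaldehyde; 2 3-bromoprop-1-ene (allyl bromide)
Product: 3 4-bromo-3-(prop-2-en-1-yloxy)benzaldehyde
Conditions: 2 (1.2 equiv), K2CO3 (1.5 equiv), DMF, rt
Reagents that add atoms: 3-bromoprop-1-ene C=CCBr
Why: Williamson ether synthesis (SN2 of the phenoxide on allyl bromide) gives an ether that should resist organolithium at −78 °C, Me3SiBr and carbonate and can later be removed under neutral conditions.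

Step 2
Reactants: 3 4-bromo-3-(prop-2-en-1-yloxy)benzaldehyde; 4 oxetan-3-one
Product: 8 4-(3-hydroxyoxetan-3-yl)-3-(prop-2-en-1-yloxy)benzaldehyde, via lithium hemiaminal alkoxide 5 (not isolated), via aryllithium 6 (not isolated), via dilithium bis-alkoxide adduct 7 (not isolated)
Conditions: morpholine (1.1 equiv), n-BuLi (1.05 equiv), THF, −20 °C, then 3; n-BuLi (1.1 equiv), −78 °C; 4 (1.3 equiv), −78 to −40 °C; AcOH (2.5 equiv), then H2O
Reagents that add atoms: oxetan-3-one O=C1COC1
Why: Lithium morpholide adds to the aldehyde and masks it in situ as an α-amino alkoxide (Comins protection), bromine–lithium exchange at −78 °C then outruns attack on the hemiaminal or the allyl ether, the aryllithium adds 1,2 to the strained ketone, and protonation collapses the hemiaminal back to the aldehyde; no stereocentre is formed (8 is achiral).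

Step 3
Reactants: 8 4-(3-hydroxyoxetan-3-yl)-3-(prop-2-en-1-yloxy)benzaldehyde; 9 1-(trimethylsilyl)-1H-imidazole
Product: 10 3-(prop-2-en-1-yloxy)-4-[3-(trimethylsilyloxy)oxetan-3-yl]benzaldehyde
Conditions: 9 (1.5 equiv), CH2Cl2, rt
Reagents that add atoms: 1-(trimethylsilyl)-1H-imidazole C[Si](C)(C)n1ccnc1
Why: O-silylation of the hindered tertiary hydroxyl by a neutral silyl-transfer reagent, which oxetane and aldehyde tolerate; the silyl ether removes the only proton that could release HBr in the next step.

Step 4
Reactants: 10 3-(prop-2-en-1-yloxy)-4-[3-(trimethylsilyloxy)oxetan-3-yl]benzaldehyde; 11 bromotrimethylsilane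
Product: 13 4-[(2S)-1-bromo-2,3-dihydroxypropan-2-yl]-3-(prop-2-en-1-yloxy)benzaldehyde, via bis-silyl ether bromide 12 (not isolated)
Conditions: 11 (1.3 equiv), chiral squaramide hydrogen-bond donor (tert-leucine 2-arylpyrrolidine amide type, 5 mol%), t-BuOMe, −78 °C; then 1 M aq HCl–THF, 0 °C
Reagents that add atoms: bromotrimethylsilane C[Si](C)(C)Br
Why: The squaramide binds the bromide of Me3SiBr, which transfers its silyl group to the oxetane oxygen, and the catalyst-bound O-silyloxetanium bromide ion pair collapses by SN2 attack of bromide on one of the two enantiotopic ring CH2 groups to give the 3-bromopropyl silyl ether 12. The closest known reaction type is the squaramide-catalysed enantioselective addition of Me3SiBr to 3-substituted and 3,3-disubstituted oxetanes. No ring is closed; the four-membered ring is opened and its strain drives the step. The new stereocentre, the fully substituted carbinol carbon, is set by enantiotopic-group selection under catalyst control (attack at the pro-S CH2 gives the S bromide), and because no bond to that carbon is made or broken here or later it should not be scrambled. The step needs this group selection and the suppression of an uncatalysed opening: the preformed tertiary silyl ether keeps HBr out of the flask, the low temperature slows the background reaction, and aldehyde and allyl ether should be inert to Me3SiBr at −78 °C. Cold aqueous acid then hydrolyses both O–Si bonds to the diol 13 without disturbing the primary bromide.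

Step 5
Reactants: 13 4-[(2S)-1-bromo-2,3-dihydroxypropan-2-yl]-3-(prop-2-en-1-yloxy)benzaldehyde
Product: 14 4-[(2S)-2-(hydroxymethyl)oxiran-2-yl]-3-(prop-2-en-1-yloxy)benzaldehyde
Conditions: K2CO3 (2 equiv), MeOH, 0 °C
Reagents that add atoms: none
Why: Intramolecular Williamson reaction (3-exo-tet SN2) in which the tertiary alkoxide displaces the neighbouring primary bromide much faster than the primary alkoxide could close a four-membered ring; the phenol is still an ether and cannot interfere, and no bond to the stereocentre changes.

Step 6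
Reactants: 14 4-[(2S)-2-(hydroxymethyl)oxiran-2-yl]-3-(prop-2-en-1-yloxy)benzaldehyde; 15 3-methylbutanoic anhydride
Product: 17 [(2R)-2-[4-formyl-2-(3-methylbutanoyloxy)phenyl]oxiran-2-yl]methyl 3-methylbutanoate, via epoxy phenol 16 (not isolated)
Conditions: Pd(PPh3)4 (3 mol%), N-methylaniline (1.3 equiv), CH2Cl2, rt; then 0 °C, 15 (4 equiv), then Et3N (6 equiv), DMAP (10 mol%)
Reagents that add atoms: 3-methylbutanoic anhydride CC(C)CC(=O)OC(=O)CC(C)C
Why: Tsuji–Trost deallylation (zerovalent palladium ionises the aryl allyl ether and the weakly basic amine takes the allyl group, leaving a neutral phenol) followed in the same flask by DMAP-catalysed acyl transfer to phenol and primary alcohol before the phenol can attack the oxirane; no bond at the stereocentre changes, and the descriptor becomes R only because CH2O-acyl now outranks the ring CH2.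

## Compound list

1 | 4-bromo-3-hydroxybenzaldehyde | O=Cc1ccc(Br)c(O)c1 | starting material
2 | 3-bromoprop-1-ene (allyl bromide) | C=CCBr | starting material
3 | 4-bromo-3-(prop-2-en-1-yloxy)benzaldehyde | O=Cc1ccc(Br)c(OCC=C)c1 | intermediate
4 | oxetan-3-one | O=C1COC1 | starting material
5 | lithium [4-bromo-3-(prop-2-en-1-yloxy)phenyl](morpholin-4-yl)methanolate, racemic, not isolated | [Li]OC(N1CCOCC1)c1ccc(Br)c(OCC=C)c1 | intermediate
6 | lithium [4-lithio-3-(prop-2-en-1-yloxy)phenyl](morpholin-4-yl)methanolate, racemic, not isolated | [Li]OC(N1CCOCC1)c1ccc([Li])c(OCC=C)c1 | intermediate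
7 | dilithium bis-alkoxide of [4-(3-hydroxyoxetan-3-yl)-3-(prop-2-en-1-yloxy)phenyl](morpholin-4-yl)methanol, racemic, not isolated | [Li]OC(N1CCOCC1)c1ccc(C2(O[Li])COC2)c(OCC=C)c1 | intermediate
8 | 4-(3-hydroxyoxetan-3-yl)-3-(prop-2-en-1-yloxy)benzaldehyde | O=Cc1ccc(C2(O)COC2)c(OCC=C)c1 | intermediate
9 | 1-(trimethylsilyl)-1H-imidazole | C[Si](C)(C)n1ccnc1 | starting material
10 | 3-(prop-2-en-1-yloxy)-4-[3-(trimethylsilyloxy)oxetan-3-yl]benzaldehyde | C[Si](C)(C)OC1(c2ccc(C=O)cc2OCC=C)COC1 | intermediate
11 | bromotrimethylsilane | C[Si](C)(C)Br | starting material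
12 | 4-[(2S)-1-bromo-2,3-bis(trimethylsilyloxy)propan-2-yl]-3-(prop-2-en-1-yloxy)benzaldehyde, not isolated | C[Si](C)(C)OC[C@@](O[Si](C)(C)C)(c1ccc(C=O)cc1OCC=C)CBr | intermediate
13 | 4-[(2S)-1-bromo-2,3-dihydroxypropan-2-yl]-3-(prop-2-en-1-yloxy)benzaldehyde | OC[C@@](O)(c1ccc(C=O)cc1OCC=C)CBr | intermediate
14 | 4-[(2S)-2-(hydroxymethyl)oxiran-2-yl]-3-(prop-2-en-1-yloxy)benzaldehyde | OC[C@@]1(c2ccc(C=O)cc2OCC=C)CO1 | intermediate
15 | 3-methylbutanoic anhydride | CC(C)CC(=O)OC(=O)CC(C)C | starting material
16 | 3-hydroxy-4-[(2S)-2-(hydroxymethyl)oxiran-2-yl]benzaldehyde, not isolated | OC[C@@]1(c2ccc(C=O)cc2O)CO1 | intermediate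
17 | [(2R)-2-[4-formyl-2-(3-methylbutanoyloxy)phenyl]oxiran-2-yl]methyl 3-methylbutanoate | CC(C)CC(=O)OC[C@@]1(c2ccc(C=O)cc2OC(=O)CC(C)C)CO1 | target

Total step count: 6. Longest linear sequence: 6 steps (from 1).

Steps most likely to fail:

Step 4. The catalyst has to tell aryl from OSiMe3 at C3, so the group selection may be poor. Traces of HBr or participation of the ortho ether oxygen may also open the ring without selectivity. The fallback moves the desymmetrisation to an acyclic substrate. It sets out from 8: dilute aqueous acid (0.5 M H2SO4, THF, 50 °C) would hydrolyse the oxetane to the achiral triol 4-(1,2,3-trihydroxypropan-2-yl)-3-(prop-2-en-1-yloxy)benzaldehyde F1. Enantioselective monosulfonylation of one of its two enantiotopic CH2OH groups (TsCl, K2CO3, Cu(OTf)2 with a chiral 2,2'-isopropylidenebis(4-phenyl-2-oxazoline), MeCN) is a known way to desymmetrise 2-substituted glycerols through a copper-bound 1,2-diol chelate. It would give (2S)-2-[4-formyl-2-(prop-2-en-1-yloxy)phenyl]-2,3-dihydroxypropyl 4-methylbenzenesulfonate F2, which K2CO3 in MeOH would close to 14, where the route is rejoined.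

Step 6. The liberated phenol may attack the oxirane (5-exo opening to a dihydrobenzofuran), or the benzylic oxirane may open, before the acylation takes place. The fallback removes the allyl group before the oxirane exists. It sets out from 13: Pd(PPh3)4 and N-methylaniline would give 4-[(2S)-1-bromo-2,3-dihydroxypropan-2-yl]-3-hydroxybenzaldehyde F3. Then 15, Et3N and DMAP would acylate phenol and primary hydroxyl, leaving the tertiary hydroxyl, to give (2S)-3-bromo-2-[4-formyl-2-(3-methylbutanoyloxy)phenyl]-2-hydroxypropyl 3-methylbutanoate F4. Ag2O in THF would close the oxirane by abstracting bromide while the neutral tertiary hydroxyl attacks, so that no free alkoxide is present to take the acyl group from the neighbouring aryl ester. This arrives directly at 17.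

Step 2. The in situ masking of the aldehyde may be incomplete, n-BuLi may attack the hemiaminal or the allyl ether, or the aryllithium may enolise the ketone instead of adding to it. The fallback uses a discrete acetal and a less basic organometal. It sets out from 3: HC(OMe)3, MeOH and catalytic TsOH would give 1-bromo-4-(dimethoxymethyl)-2-(prop-2-en-1-yloxy)benzene F5. Bromine–lithium exchange (n-BuLi, THF, −78 °C), transmetalation with CeCl3 and addition to 4 would give 3-[4-(dimethoxymethyl)-2-(prop-2-en-1-yloxy)phenyl]oxetan-3-ol F6. Aqueous citric acid in THF would hydrolyse the acetal and return the route to 8.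

Further compounds

F1 | step 4 | 4-(1,2,3-trihydroxypropan-2-yl)-3-(prop-2-en-1-yloxy)benzaldehyde | OCC(O)(CO)c1ccc(C=O)cc1OCC=C
F2 | step 4 | (2S)-2-[4-formyl-2-(prop-2-en-1-yloxy)phenyl]-2,3-dihydroxypropyl 4-methylbenzenesulfonate | OC[C@@](O)(c1ccc(C=O)cc1OCC=C)COS(=O)(=O)c1ccc(C)cc1
F3 | step 6 | 4-[(2S)-1-bromo-2,3-dihydroxypropan-2-yl]-3-hydroxybenzaldehyde | OC[C@@](O)(c1ccc(C=O)cc1O)CBr
F4 | step 6 | (2S)-3-bromo-2-[4-formyl-2-(3-methylbutanoyloxy)phenyl]-2-hydroxypropyl 3-methylbutanoate | CC(C)CC(=O)OC[C@@](O)(c1ccc(C=O)cc1OC(=O)CC(C)C)CBr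
F5 | step 2 | 1-bromo-4-(dimethoxymethyl)-2-(prop-2-en-1-yloxy)benzene | COC(OC)c1ccc(Br)c(OCC=C)c1
F6 | step 2 | 3-[4-(dimethoxymethyl)-2-(prop-2-en-1-yloxy)phenyl]oxetan-3-ol | COC(OC)c1ccc(C2(O)COC2)c(OCC=C)c1
A1 | direct plan | tert-butyl 2-[4-(1,3-dioxolan-2-yl)-2-(methoxymethoxy)phenyl]prop-2-enoate | COCOc1cc(C2OCCO2)ccc1C(=C)C(=O)OC(C)(C)C
A2 | direct plan | 3-hydroxy-4-(3-hydroxyprop-1-en-2-yl)benzaldehyde | O=Cc1ccc(C(=C)CO)c(O)c1
A3 | direct plan | 5-formyl-2-(3-hydroxyprop-1-en-2-yl)phenyl 3-methylbutanoate | CC(C)CC(=O)Oc1cc(C=O)ccc1C(=C)CO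
A4 | direct plan | 5-formyl-2-[(2S)-2-(hydroxymethyl)oxiran-2-yl]phenyl 3-methylbutanoate | OC[C@@]1(c2ccc(C=O)cc2OC(=O)CC(C)C)CO1
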